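**Retrosynthetic overview**

- The target is the meso (R,S) dibenzylbutane carrying two syringyl rings. The strategy rests on this reading of each ring: aryl C1 (which carries benzylic C7) is the β-carbon of an enone, C3 and C5 (the OMe carbons) are the carbonyl carbons of a cyclohexane-1,3-dione, and C4 (the phenol carbon) is the carbon between them.
- The C4–OH and C4'–OH bonds are made last, by lithiation between the two methoxy groups, borylation and oxidation. The two arenes come from iodine/methanol aromatization of a bis(cyclohexane-1,3-dione).
- Key disconnection: C1–C2 (Michael) and C3–C4 (Claisen) of each ring, leading back to an acyclic meso bis-enone and two molecules of dimethyl malonate. Both carbocycles close in the same flask and are aromatized together afterwards.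
- The bis-enone comes from ozonolysis and double Wittig olefination of cis-4,5-dimethylcyclohexene. Its cis methyl groups, derived from cis-1,2,3,6-tetrahydrophthalic anhydride via the diol and ditosylate, become the meso C8/C8' pair.

Key step: step 5

**Route**

Step 1
Reactants: 1 cis-1,2,3,6-tetrahydrophthalic anhydride
Product: 2 cis-cyclohex-4-ene-1,2-diyldimethanol (meso)
Conditions: LiAlH4 (1.5 equiv), THF, 0 °C → reflux; then H2O, 15% aq NaOH, H2O
Reagents that add atoms: none
Why: LiAlH4 reduction of a cyclic anhydride gives the 1,4-diol, the isolated alkene is inert to hydride, and the two ring stereocenters are not touched, so the cis relationship is kept.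

Step 2
Reactants: 2 cis-cyclohex-4-ene-1,2-diyldimethanol
Product: 3 cis-cyclohex-4-ene-1,2-diylbis(methylene) bis(4-methylbenzenesulfonate)
Conditions: TsCl (2.5 equiv), pyridine, 0 °C → 4 °C
Reagents that add atoms: p-toluenesulfonyl chloride, Cc1ccc(cc1)S(Cl)(=O)=O
Why: O-sulfonylation of two primary alcohols in cold pyridine, where low temperature and excess TsCl should keep the monotosylate from closing to the bicyclic tetrahydrofuran; no stereocenter takes part.

Step 3
Reactants: 3 cis-cyclohex-4-ene-1,2-diylbis(methylene) bis(4-methylbenzenesulfonate)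
Product: 4 cis-4,5-dimethylcyclohexene (meso)
Conditions: LiAlH4 (3 equiv), THF, reflux; H2O/aq NaOH work-up; pentane extraction, water wash, distillation through a short fractionating column
Reagents that add atoms: none
Why: SN2 hydride displacement of primary tosylates by LiAlH4 (reductive deoxygenation) turns both CH2OTs groups into methyl groups without touching the alkene or the cis stereocenters.

Step 4
Reactants: 4 cis-4,5-dimethylcyclohexene; 5 1-(triphenylphosphoranylidene)propan-2-one (2.4 equiv)
Product: 8 meso-(3E,6R,7S,9E)-6,7-dimethyldodeca-3,9-diene-2,11-dione, via ozonide 6 (not isolated), via dialdehyde 7 (not isolated)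
Conditions: O3, CH2Cl2, −78 °C; N2 purge; PPh3 (1.1 equiv), −78 °C → rt; then 5, rt → 40 °C
Reagents that add atoms: none
Why: Ozonolysis of the only alkene and PPh3 reduction of the ozonide should give the meso dialdehyde, whose stereocenters are β to the carbonyls and cannot epimerize, and the stabilized ylide then effects a twofold Wittig olefination that is reliably E-selective, all ozone-derived oxygen leaving as Ph3P=O.

Step 5
Reactants: 8 meso-(3E,6R,7S,9E)-6,7-dimethyldodeca-3,9-diene-2,11-dione; 9 dimethyl malonate (2.4 equiv)
Product: 13 meso-5,5'-[(2R,3S)-2,3-dimethylbutane-1,4-diyl]bis(cyclohexane-1,3-dione), via bis(Michael adduct) 10 (not isolated), via bis(keto ester) 11 (not isolated), via bis(keto acid) 12 (not isolated)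
Conditions: NaOMe (2.5 equiv), MeOH, reflux; then 5 M aq NaOH, reflux; then conc. HCl to pH 1, reflux
Reagents that add atoms: none
Why: Methoxide generates the malonate anion, which adds in a Michael reaction to the β-carbon of each E-enone (ring bond C1–C2); after proton transfer the methyl-ketone enolate attacks one malonate ester in a Claisen condensation (ring bond C3–C4) with loss of methoxide, and saponification followed by acid-promoted decarboxylation of the β-keto acid leaves the 1,3-dione. The closest known reaction type is the malonate Michael–Claisen annulation of alk-3-en-2-ones to 5-substituted cyclohexane-1,3-diones (the dimedone synthesis), run here at both ends of one chain. Each ring closes in a 6-(enolendo)-exo-trig mode, the only workable one because the internal enolate could reach the ester only through a four-membered ring. No new stereocenter survives, since ring C5 of each dione carries two identical arms, and the meso C8/C8' pair stays two carbons away from any enolizable position throughout. The selectivity needed is intermolecular malonate addition ahead of base-induced reactions of the bis-enone itself (γ-deprotonation with five-ring vinylogous Michael closure, aldol oligomerization); it is secured by the far higher acidity of malonate, which makes it the only carbanion present in quantity, by its excess, and by the drain of each adduct into the doubly stabilized dione enolate.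

Step 6
Reactants: 13 meso-5,5'-[(2R,3S)-2,3-dimethylbutane-1,4-diyl]bis(cyclohexane-1,3-dione)
Product: 14 meso-1,1'-[(2R,3S)-2,3-dimethylbutane-1,4-diyl]bis(3,5-dimethoxybenzene)
Conditions: I2 (4.5 equiv), MeOH, reflux; aq Na2S2O3 work-up
Reagents that add atoms: methanol, CO
Why: Iodine–methanol oxidative aromatization of cyclohexane-1,3-diones, in which HI formed in the flask catalyses conversion of each dione to its methyl enol ether and dienol ether, and α-iodination with loss of HI then gives the arene (one I2 per ring), so each dione carbonyl carbon ends as an aryl C–OMe while the remote stereocenters are untouched.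

Step 7
Reactants: 14 meso-1,1'-[(2R,3S)-2,3-dimethylbutane-1,4-diyl]bis(3,5-dimethoxybenzene)
Product: 17 meso-4,4'-[(2R,3S)-2,3-dimethylbutane-1,4-diyl]bis(2,6-dimethoxyphenol), via bis(aryllithium) 15 (not isolated), via bis(dimethyl boronate) 16 (not isolated)
Conditions: n-BuLi (3 equiv), TMEDA (3 equiv), THF, 0 °C → rt; B(OMe)3 (4 equiv), −78 °C → rt; AcOH, 30% aq H2O2, 0 °C → rt; aq Na2SO3
Reagents that add atoms: hydrogen peroxide, OO
Why: Directed ortho-metalation removes the proton flanked by two methoxy groups on each ring (the most acidic, doubly coordinated site), the aryllithiums are trapped by B(OMe)3, and peroxide-induced 1,2-migration of the aryl group from boron to oxygen followed by hydrolysis should give the phenols at C4 and C4'.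

**Compound list**

1 | cis-1,2,3,6-tetrahydrophthalic anhydride, (3aR,7aS), meso | O=C1OC(=O)[C@H]2CC=CC[C@@H]12 | starting material
2 | cis-cyclohex-4-ene-1,2-diyldimethanol, (1R,2S), meso | OC[C@@H]1CC=CC[C@@H]1CO | intermediate
3 | cis-cyclohex-4-ene-1,2-diylbis(methylene) bis(4-methylbenzenesulfonate) | Cc1ccc(cc1)S(=O)(=O)OC[C@@H]1CC=CC[C@@H]1COS(=O)(=O)c1ccc(C)cc1 | intermediate
4 | cis-4,5-dimethylcyclohexene, (4R,5S), meso | C[C@@H]1CC=CC[C@@H]1C | intermediate
5 | 1-(triphenylphosphoranylidene)propan-2-one | CC(=O)C=P(c1ccccc1)(c1ccccc1)c1ccccc1 | starting material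
6 | cis-3,4-dimethyl-7,8,9-trioxabicyclo[4.2.1]nonane (secondary ozonide of 4, bridgehead isomers not specified) | C[C@@H]1CC2OOC(O2)C[C@@H]1C | intermediate
7 | meso-(3R,4S)-3,4-dimethylhexanedial | O=CC[C@@H](C)[C@@H](C)CC=O | intermediate
8 | meso-(3E,6R,7S,9E)-6,7-dimethyldodeca-3,9-diene-2,11-dione | CC(=O)/C=C/C[C@@H](C)[C@@H](C)C/C=C/C(C)=O | intermediate
9 | dimethyl malonate | COC(=O)CC(=O)OC | starting material
10 | tetramethyl 2,2'-[(6R,7S)-6,7-dimethyl-2,11-dioxododecane-4,9-diyl]dimalonate (C4/C9 epimers not specified) | CC(=O)CC(C[C@@H](C)[C@@H](C)CC(CC(C)=O)C(C(=O)OC)C(=O)OC)C(C(=O)OC)C(=O)OC | intermediate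
11 | dimethyl 6,6'-[(2R,3S)-2,3-dimethylbutane-1,4-diyl]bis(2,4-dioxocyclohexane-1-carboxylate) (formed as its disodium enolate; ring stereocenters not specified) | COC(=O)C1C(=O)CC(=O)CC1C[C@@H](C)[C@@H](C)CC1CC(=O)CC(=O)C1C(=O)OC | intermediate
12 | 6,6'-[(2R,3S)-2,3-dimethylbutane-1,4-diyl]bis(2,4-dioxocyclohexane-1-carboxylic acid) (formed as its sodium salt; ring stereocenters not specified) | OC(=O)C1C(=O)CC(=O)CC1C[C@@H](C)[C@@H](C)CC1CC(=O)CC(=O)C1C(=O)O | intermediate
13 | meso-5,5'-[(2R,3S)-2,3-dimethylbutane-1,4-diyl]bis(cyclohexane-1,3-dione) | O=C1CC(=O)CC(C[C@@H](C)[C@@H](C)CC2CC(=O)CC(=O)C2)C1 | intermediate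
14 | meso-1,1'-[(2R,3S)-2,3-dimethylbutane-1,4-diyl]bis(3,5-dimethoxybenzene) | COc1cc(C[C@@H](C)[C@@H](C)Cc2cc(OC)cc(OC)c2)cc(OC)c1 | intermediate
15 | [(2R,3S)-2,3-dimethylbutane-1,4-diyl]bis(2,6-dimethoxy-4,1-phenylene)dilithium | [Li]c1c(OC)cc(C[C@@H](C)[C@@H](C)Cc2cc(OC)c([Li])c(OC)c2)cc1OC | intermediate
16 | tetramethyl {[(2R,3S)-2,3-dimethylbutane-1,4-diyl]bis(2,6-dimethoxy-4,1-phenylene)}diboronate | COB(OC)c1c(OC)cc(C[C@@H](C)[C@@H](C)Cc2cc(OC)c(B(OC)OC)c(OC)c2)cc1OC | intermediate
17 | meso-4,4'-[(2R,3S)-2,3-dimethylbutane-1,4-diyl]bis(2,6-dimethoxyphenol) | COc1cc(C[C@@H](C)[C@@H](C)Cc2cc(OC)c(O)c(OC)c2)cc(OC)c1O | target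

**Step count**

Total steps: 7. Longest linear sequence: 7 steps (1 → 2 → 3 → 4 → 8 → 13 → 14 → 17).

**Steps most likely to fail, with fallbacks**

Step 5. The risk is that base-induced self-reaction of the bis-enone (γ-deprotonation followed by intramolecular vinylogous Michael closure, or aldol oligomerization) outruns the second annulation, or that the sequence stalls after one ring has formed. The fallback inverts the roles of the partners so that the acceptor carries no enolizable methyl ketone. It sets out from 4: ozonolysis and PPh3 reduction as in step 4 (via 6 and 7), then Wittig olefination with methyl (triphenylphosphoranylidene)acetate in CH2Cl2, should give dimethyl (2E,5R,6S,8E)-5,6-dimethyldeca-2,8-dienedioate F1. Heating F1 with methyl acetoacetate (2.4 equiv) and NaOMe in MeOH should add the acetoacetate to each enoate β-carbon, giving dimethyl (5R,6S)-3,8-bis(1-methoxy-1,3-dioxobutan-2-yl)-5,6-dimethyldecanedioate F2. Its acetyl methyl groups then close onto the chain esters by Claisen condensation to the same bis(keto ester) 11. Aqueous NaOH and then HCl with heating, as in step 5, pass through 12 and bring the sequence back to the route at 13.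

Step 6. The risk is incomplete O-methylation during aromatization (mixtures of phenols and ethers), iodination of the very electron-rich rings, or aromatization of only one ring. The fallback separates dehydrogenation from etherification. It sets out from 13: catalytic dehydrogenation over Pd/C (palladium metal on charcoal) in refluxing mesitylene under N2 should give 5,5'-[(2R,3S)-2,3-dimethylbutane-1,4-diyl]bis(benzene-1,3-diol) F3. Exhaustive O-methylation of F3 with dimethyl sulfate and K2CO3 in refluxing acetone returns to the route at 14.

Step 7. The risk is metalation of only one ring, protodeboronation of the hindered, electron-rich boronate before the boron-to-oxygen shift, or over-oxidation of the electron-rich phenol by peroxide. The fallback makes the C–O bond by acyl-to-oxygen migration instead of through boron. It sets out from 14: lithiation as in step 7 to 15, then quenching with DMF and aqueous NH4Cl, should give 4,4'-[(2R,3S)-2,3-dimethylbutane-1,4-diyl]bis(2,6-dimethoxybenzaldehyde) F4. This dialdehyde is stable and can be purified, and partly formylated material can be resubjected. Baeyer–Villiger oxidation with mCPBA in CH2Cl2, in which the electron-rich aryl group migrates, should give [(2R,3S)-2,3-dimethylbutane-1,4-diyl]bis(2,6-dimethoxy-4,1-phenylene) diformate F5. Methanolysis of F5 with K2CO3 in MeOH arrives at 17.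

**Further compounds**

F1 | step 5 | dimethyl (2E,5R,6S,8E)-5,6-dimethyldeca-2,8-dienedioate | COC(=O)/C=C/C[C@@H](C)[C@@H](C)C/C=C/C(=O)OC
F2 | step 5 | dimethyl (5R,6S)-3,8-bis(1-methoxy-1,3-dioxobutan-2-yl)-5,6-dimethyldecanedioate | COC(=O)CC(C[C@@H](C)[C@@H](C)CC(CC(=O)OC)C(C(C)=O)C(=O)OC)C(C(C)=O)C(=O)OC
F3 | step 6 | 5,5'-[(2R,3S)-2,3-dimethylbutane-1,4-diyl]bis(benzene-1,3-diol) | Oc1cc(O)cc(C[C@@H](C)[C@@H](C)Cc2cc(O)cc(O)c2)c1
F4 | step 7 | 4,4'-[(2R,3S)-2,3-dimethylbutane-1,4-diyl]bis(2,6-dimethoxybenzaldehyde) | COc1cc(C[C@@H](C)[C@@H](C)Cc2cc(OC)c(C=O)c(OC)c2)cc(OC)c1C=O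
F5 | step 7 | [(2R,3S)-2,3-dimethylbutane-1,4-diyl]bis(2,6-dimethoxy-4,1-phenylene) diformate | COc1cc(C[C@@H](C)[C@@H](C)Cc2cc(OC)c(OC=O)c(OC)c2)cc(OC)c1OC=O
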